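**Plan**
- Retrosynthesis: the lactol O–H is traced back to a 1-phenylethyl acetal; the diaryl ether C–O bond of the seven-membered ring (ring-A oxygen to the ring-B carbon next to the lactol carbon) is cut next; then three C–C bonds of ring A are cut: C(OH)–C(CH2O), C(OMe)–CH and C(OH)–C(CO2Ar).
- Enabling feature: ring A is a pentasubstituted benzene whose oxygen-bearing carbon lies between the ester-bearing carbon and the hydroxymethyl-bearing carbon, with the methoxy carbon meta to that oxygen and one ring CH. This is the pattern a vinylketene/alkoxyalkyne benzannulation delivers.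
- Forward: ring B is brominated, formylated and acylated with an enone acid; diazo transfer gives the diazoketone; the benzannulation builds ring A as a depside with a free phenol.
- An Ullmann etherification then closes the dioxepinone ring, and unmasking closes the hydroxyphthalide ring last.
- Stereochemistry: the single lactol centre is fixed as an acetal with (S)-1-phenylethanol, the (R)-acetal diastereomer is separated from the epimeric mixture (the remainder is re-equilibrated and recycled), and hydrogenolysis releases the (R)-lactol without breaking a bond to the stereocentre.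

Key step: step 13

Assumption: the lactol carbon epimerises by ring–chain tautomerism in protic or basic media, so the target is taken to be the (R)-lactol as released in the last, neutral step and isolated from aprotic solvent without aqueous work-up.

Abbreviation: Ar = 3-(benzyloxy)-4-[(benzyloxy)carbonyl]-6-bromo-5-(dimethoxymethyl)-2-methylphenyl, the aryl group of the ring-B phenol obtained in step 6.

**Ring B**

Step 1
Reactants: 1 2,4-dihydroxy-3-methylbenzoic acid
Product: 2 benzyl 2,4-dihydroxy-3-methylbenzoate
Conditions: BnBr, KHCO3, DMF, rt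
Reagents that add atoms: benzyl bromide, BrCc1ccccc1
Why: Carboxylate O-alkylation under hydrogen carbonate leaves the phenols alone and installs an ester that can later be removed by hydrogenolysis without hydrolytic risk to the depsidone lactone.

Step 2
Reactants: 2 benzyl 2,4-dihydroxy-3-methylbenzoate
Product: 3 benzyl 5-bromo-2,4-dihydroxy-3-methylbenzoate
Conditions: NBS, MeCN, 0 °C
Reagents that add atoms: N-bromosuccinimide, O=C1CCC(=O)N1Br
Why: Electrophilic aromatic bromination should take C5, the only free position ortho or para to both hydroxyl groups, and places the halogen needed for the later diaryl ether closure.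

Step 3
Reactants: 3 benzyl 5-bromo-2,4-dihydroxy-3-methylbenzoate
Product: 4 benzyl 5-bromo-2-hydroxy-4-(methoxymethoxy)-3-methylbenzoate
Conditions: MOMCl, i-Pr2NEt, CH2Cl2, 0 °C → rt
Reagents that add atoms: chloromethyl methyl ether, COCCl
Why: Williamson-type alkylation should go to the C4 hydroxyl, because the C2 hydroxyl is held in a hydrogen bond to the ester carbonyl.

Step 4
Reactants: 4 benzyl 5-bromo-2-hydroxy-4-(methoxymethoxy)-3-methylbenzoate
Product: 5 benzyl 2-(benzyloxy)-5-bromo-4-(methoxymethoxy)-3-methylbenzoate
Conditions: BnBr, K2CO3, DMF, 60 °C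
Reagents that add atoms: benzyl bromide, BrCc1ccccc1
Why: Williamson etherification under more forcing carbonate conditions benzylates the remaining chelated hydroxyl, which must stay masked until the end.

Step 5
Reactants: 5 benzyl 2-(benzyloxy)-5-bromo-4-(methoxymethoxy)-3-methylbenzoate
Product: 7 benzyl 2-(benzyloxy)-5-bromo-6-formyl-4-(methoxymethoxy)-3-methylbenzoate, via arylmagnesium chloride 6 (not isolated)
Conditions: TMPMgCl·LiCl, THF, −20 → 0 °C; DMF; aq. NH4Cl
Reagents that add atoms: N,N-dimethylformamide, CN(C)C=O
Why: Directed ortho-magnesiation with the Knochel–Hauser base TMPMgCl·LiCl should remove the only ring hydrogen, acidified by the flanking ester and bromine, without bromine–magnesium exchange or attack on the ester, and arylmagnesium 6 is then formylated by DMF.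

Step 6
Reactants: 7 benzyl 2-(benzyloxy)-5-bromo-6-formyl-4-(methoxymethoxy)-3-methylbenzoate
Product: 8 benzyl 2-(benzyloxy)-5-bromo-6-(dimethoxymethyl)-4-hydroxy-3-methylbenzoate
Conditions: HC(OMe)3, MeOH, TsOH (cat.), 50 °C
Reagents that add atoms: trimethyl orthoformate, COC(OC)OC; methanol, CO
Why: Acid-catalysed acetalisation masks the aldehyde for the later enolate and base chemistry, and the same acidic methanol (in which the dimethyl acetal only exchanges with itself) cleaves the MOM ether and frees the one hydroxyl that is to be acylated.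

**Enone acid**

Step 7
Reactants: 9 butane-2,3-dione
Product: 10 tert-butyl (E)-3-methyl-4-oxopent-2-enoate
Conditions: Ph3P=CHCO2t-Bu, CH2Cl2, rt, 9 in excess
Reagents that add atoms: tert-butyl (triphenylphosphoranylidene)acetate, CC(C)(C)OC(=O)C=P(c1ccccc1)(c1ccccc1)c1ccccc1
Why: Wittig olefination of one carbonyl of the symmetrical diketone with a stabilised ylide should give the E enoate (ester trans to acetyl), and the excess of diketone suppresses double olefination.

Step 8
Reactants: 10 tert-butyl (E)-3-methyl-4-oxopent-2-enoate
Product: 11 (E)-3-methyl-4-oxopent-2-enoic acid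
Conditions: TFA, CH2Cl2, 0 °C → rt
Reagents that add atoms: none
Why: Acidolysis of the tert-butyl ester with loss of isobutene frees the acid without any base or nucleophile that could add to the enone, and the E acid cannot lactolise.

**Diazoketone**

Step 9
Reactants: 8 benzyl 2-(benzyloxy)-5-bromo-6-(dimethoxymethyl)-4-hydroxy-3-methylbenzoate; 11 (E)-3-methyl-4-oxopent-2-enoic acid
Product: 12 Ar (E)-3-methyl-4-oxopent-2-enoate
Conditions: EDC·HCl, DMAP, CH2Cl2, rt
Reagents that add atoms: none
Why: Steglich-type carbodiimide esterification acylates the only free hydroxyl of 8, and the acetal, benzyl groups and aryl bromide are inert to it.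

Step 10
Reactants: 12 Ar (E)-3-methyl-4-oxopent-2-enoate
Product: 14 Ar (E)-5-diazo-3-methyl-4-oxopent-2-enoate, via trifluoroacetyl ketone 13 (not isolated)
Conditions: LiN(SiMe3)2, THF, −78 °C; CF3CO2CH2CF3; aq. NH4Cl; then MsN3, Et3N, H2O, MeCN, rt
Reagents that add atoms: methanesulfonyl azide, CS(=O)(=O)N=[N+]=[N-]
Why: In this detrifluoroacetylative (Regitz-type) diazo transfer the kinetic enolate of the methyl ketone is C-trifluoroacetylated and diketone 13 passes its activating acyl group to mesyl azide; this is preferred to acylation of diazomethane by an acid chloride, which would be undermined by dipolar cycloaddition to the electron-poor double bond, and the E geometry is not touched.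

**Alkyne**

Step 11
Reactants: 15 trichloroethylene
Product: 17 (E)-1,2-dichloro-1-methoxyethene, via dichloroacetylene 16 (not isolated)
Conditions: KH, MeOH, THF, 0 °C → rt
Reagents that add atoms: methanol, CO
Why: Base-induced loss of HCl gives dichloroacetylene 16, to which methoxide adds anti, which is the standard entry to dichlorovinyl ethers as alkoxyalkyne precursors.

Step 12
Reactants: 17 (E)-1,2-dichloro-1-methoxyethene
Product: 21 1-methoxy-3-(triisopropylsilyloxy)prop-1-yne, via chloro(methoxy)ethyne 18 (not isolated), via lithium methoxyacetylide 19 (not isolated), via lithium 3-methoxyprop-2-yn-1-olate 20 (not isolated)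
Conditions: n-BuLi (2 equiv), THF, −78 → −40 °C; (CH2O)n, −40 → 0 °C; TIPSOTf, −78 → 0 °C
Reagents that add atoms: formaldehyde (as paraformaldehyde), C=O; triisopropylsilyl triflate, CC(C)[Si](OS(=O)(=O)C(F)(F)F)(C(C)C)C(C)C
Why: Vinyl deprotonation with loss of LiCl gives chloroalkyne 18, chlorine–lithium exchange gives acetylide 19 (LiC≡COMe), which adds to formaldehyde, and silylation of alkoxide 20 in the flask avoids isolating the acid-sensitive 3-alkoxypropargyl alcohol.

**Ring A and the depsidone**

Step 13
Reactants: 14 Ar (E)-5-diazo-3-methyl-4-oxopent-2-enoate; 21 1-methoxy-3-(triisopropylsilyloxy)prop-1-yne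
Product: 24 Ar 2-hydroxy-4-methoxy-6-methyl-3-[(triisopropylsilyloxy)methyl]benzoate (bromo depside bearing a free ring-A phenol), via vinylketene 22 (not isolated), via 4-vinylcyclobutenone 23 (not isolated)
Conditions: hν (365 nm), ClCH2CH2Cl, rt, 21 in excess; then 80 °C
Reagents that add atoms: none
Why: Irradiation expels N2 and the Wolff shift of the alkenyl group gives vinylketene 22, whose ketene C=C adds across the electron-rich alkyne 21 in a (2+2) step to 4-vinylcyclobutenone 23; warming opens the four-membered ring (4π) and the ketene so formed recloses onto the enoate terminus. This is the Danheiser benzannulation of a diazoketone-derived vinylketene with an alkoxyalkyne. Ring A closes by thermal 6π electrocyclisation (new bond from the former ketene carbonyl carbon to the ester-bearing alkene carbon) followed by tautomerisation to the phenol, and the other two new ring bonds (carbonyl carbon to the silyloxymethyl-bearing alkyne carbon, ketene CH to the methoxy-bearing alkyne carbon) come from the (2+2) step. No stereocentre is formed. The step needs one regiochemistry in the (2+2) addition, which the polarisation of the ynol ether secures (its carbon remote from OMe attacks the ketene carbonyl carbon), and an E enoate, provided by the Wittig-derived geometry of 14, so that the ester sits outside in the 6π closure and cannot trap the ketene. Long-wavelength light should leave the aryl bromide alone, and a methyl ynol ether has no retro-ene pathway at the temperature of the thermal stage.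

Step 14
Reactants: 24 Ar 2-hydroxy-4-methoxy-6-methyl-3-[(triisopropylsilyloxy)methyl]benzoate
Product: 25 benzyl 8-(benzyloxy)-6-(dimethoxymethyl)-3-methoxy-1,9-dimethyl-11-oxo-4-[(triisopropylsilyloxy)methyl]-11H-dibenzo[b,e][1,4]dioxepine-7-carboxylate
Conditions: CuI, N,N-dimethylglycine, Cs2CO3, 1,4-dioxane, 100 °C
Reagents that add atoms: none
Why: In this intramolecular Ullmann diaryl ether synthesis the ring-A phenoxide is arylated at the ring-B C–Br bond under CuI/amino acid catalysis, the depside ester holding the partners in place for closure of the seven-membered dioxepinone ring, and the weakly polar medium is chosen to disfavour ionic side reactions of the phenoxide.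

**Lactol and stereocentre**

Step 15
Reactants: 25 depsidone acetal
Product: 27 racemic lactol (hydroxyphthalide fused to ring B; free ring-B phenol; ring-A CH2OTIPS), via depsidone aldehyde 26 (not isolated)
Conditions: 1 M HCl, THF, rt; then H2 (1 atm), Pd/C, EtOAc, rt
Reagents that add atoms: water, O
Why: Dilute acid hydrolyses the dimethyl acetal to aldehyde 26 while the TIPS ether survives, and hydrogenolysis of the benzyl ester and ether then lets the freed carboxylic acid add to the neighbouring aldehyde, which closes the hydroxyphthalide as a racemate (no control at the lactol centre here).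

Step 16
Reactants: 27 racemic lactol
Product: 29 (R)-acetal of 27 with (S)-1-phenylethanol (acetal carbon R; the lactol oxygen carries the (S)-1-phenylethyl group), via epimeric acetal mixture 28 (not isolated)
Conditions: (S)-1-phenylethanol, CSA (cat.), 4 Å molecular sieves, CH2Cl2, rt; chromatography; the fraction holding the other epimer is returned to the same conditions
Reagents that add atoms: (S)-1-phenylethanol, C[C@H](O)c1ccccc1
Why: Acid-catalysed pseudo-ester (acetal) formation of the hydroxyphthalide through the phthalidyl oxocarbenium ion gives both epimers at the acetal carbon as mixture 28, from which the (R)-acetal 29 is separated as a diastereomer while the remaining epimer is re-exposed to the same acid, under which the acetal carbon equilibrates again, so the stereocentre is set by diastereomer separation with recycling.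

Step 17
Reactants: 29 (R)-acetal with silyl ether
Product: 30 (R)-acetal with free ring-A hydroxymethyl group
Conditions: HF·pyridine, pyridine, THF, 0 °C → rt
Reagents that add atoms: none
Why: Fluoride-mediated cleavage of the silyl ether under pyridine-buffered conditions leaves the acetal stereocentre, both lactones and the diaryl ether untouched.

Step 18
Reactants: 30 (R)-acetal with free ring-A hydroxymethyl group
Product: 31 target depsidone, (R)-lactol
Conditions: H2 (1 atm), Pd(OH)2/C, EtOAc, rt; filtration, evaporation
Reagents that add atoms: none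
Why: Hydrogenolysis cleaves the benzylic C–O bond of the 1-phenylethyl group and not a bond to the acetal carbon, so the lactol is released with retention as the (R) enantiomer in a neutral aprotic medium in which ring–chain tautomerism is slow.

**Compound list**

1 | 2,4-dihydroxy-3-methylbenzoic acid | Cc1c(O)ccc(C(O)=O)c1O | starting material
2 | benzyl 2,4-dihydroxy-3-methylbenzoate | Cc1c(O)ccc(C(=O)OCc2ccccc2)c1O | intermediate
3 | benzyl 5-bromo-2,4-dihydroxy-3-methylbenzoate | Cc1c(O)c(Br)cc(C(=O)OCc2ccccc2)c1O | intermediate
4 | benzyl 5-bromo-2-hydroxy-4-(methoxymethoxy)-3-methylbenzoate | Cc1c(OCOC)c(Br)cc(C(=O)OCc2ccccc2)c1O | intermediate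
5 | benzyl 2-(benzyloxy)-5-bromo-4-(methoxymethoxy)-3-methylbenzoate | Cc1c(OCOC)c(Br)cc(C(=O)OCc2ccccc2)c1OCc3ccccc3 | intermediate
6 | {3-(benzyloxy)-2-[(benzyloxy)carbonyl]-6-bromo-5-(methoxymethoxy)-4-methylphenyl}magnesium chloride | Cc1c(OCOC)c(Br)c([Mg]Cl)c(C(=O)OCc2ccccc2)c1OCc3ccccc3 | intermediate
7 | benzyl 2-(benzyloxy)-5-bromo-6-formyl-4-(methoxymethoxy)-3-methylbenzoate | Cc1c(OCOC)c(Br)c(C=O)c(C(=O)OCc2ccccc2)c1OCc3ccccc3 | intermediate
8 | benzyl 2-(benzyloxy)-5-bromo-6-(dimethoxymethyl)-4-hydroxy-3-methylbenzoate | Cc1c(O)c(Br)c(C(OC)OC)c(C(=O)OCc2ccccc2)c1OCc3ccccc3 | intermediate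
9 | butane-2,3-dione | CC(=O)C(C)=O | starting material
10 | tert-butyl (E)-3-methyl-4-oxopent-2-enoate | CC(=O)/C(C)=C/C(=O)OC(C)(C)C | intermediate
11 | (E)-3-methyl-4-oxopent-2-enoic acid | CC(=O)/C(C)=C/C(O)=O | intermediate
12 | 3-(benzyloxy)-4-[(benzyloxy)carbonyl]-6-bromo-5-(dimethoxymethyl)-2-methylphenyl (E)-3-methyl-4-oxopent-2-enoate | CC(=O)/C(C)=C/C(=O)Oc1c(C)c(OCc2ccccc2)c(C(=O)OCc3ccccc3)c(C(OC)OC)c1Br | intermediate
13 | Ar (E)-7,7,7-trifluoro-3-methyl-4,6-dioxohept-2-enoate | O=C(CC(=O)/C(C)=C/C(=O)Oc1c(C)c(OCc2ccccc2)c(C(=O)OCc3ccccc3)c(C(OC)OC)c1Br)C(F)(F)F | intermediate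
14 | Ar (E)-5-diazo-3-methyl-4-oxopent-2-enoate | [N-]=[N+]=CC(=O)/C(C)=C/C(=O)Oc1c(C)c(OCc2ccccc2)c(C(=O)OCc3ccccc3)c(C(OC)OC)c1Br | intermediate
15 | trichloroethylene | ClC=C(Cl)Cl | starting material
16 | dichloroacetylene | ClC#CCl | intermediate
17 | (E)-1,2-dichloro-1-methoxyethene | CO/C(Cl)=C\Cl | intermediate
18 | chloro(methoxy)ethyne | COC#CCl | intermediate
19 | lithium methoxyacetylide | COC#C[Li] | intermediate
20 | lithium 3-methoxyprop-2-yn-1-olate | COC#CCO[Li] | intermediate
21 | 1-methoxy-3-(triisopropylsilyloxy)prop-1-yne | COC#CCO[Si](C(C)C)(C(C)C)C(C)C | intermediate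
22 | Ar (E)-3-methyl-5-oxopenta-2,4-dienoate (vinylketene) | O=C=C/C(C)=C/C(=O)Oc1c(C)c(OCc2ccccc2)c(C(=O)OCc3ccccc3)c(C(OC)OC)c1Br | intermediate
23 | Ar (E)-3-{2-methoxy-4-oxo-3-[(triisopropylsilyloxy)methyl]cyclobut-2-en-1-yl}but-2-enoate (racemic) | O=C1C(CO[Si](C(C)C)(C(C)C)C(C)C)=C(OC)C1/C(C)=C/C(=O)Oc2c(C)c(OCc3ccccc3)c(C(=O)OCc4ccccc4)c(C(OC)OC)c2Br | intermediate
24 | Ar 2-hydroxy-4-methoxy-6-methyl-3-[(triisopropylsilyloxy)methyl]benzoate | COc1cc(C)c(C(=O)Oc2c(C)c(OCc3ccccc3)c(C(=O)OCc4ccccc4)c(C(OC)OC)c2Br)c(O)c1CO[Si](C(C)C)(C(C)C)C(C)C | intermediate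
25 | benzyl 8-(benzyloxy)-6-(dimethoxymethyl)-3-methoxy-1,9-dimethyl-11-oxo-4-[(triisopropylsilyloxy)methyl]-11H-dibenzo[b,e][1,4]dioxepine-7-carboxylate | COc1cc(C)c2c(c1CO[Si](C(C)C)(C(C)C)C(C)C)Oc1c(c(C)c(OCc3ccccc3)c(C(=O)OCc4ccccc4)c1C(OC)OC)OC2=O | intermediate
26 | benzyl 8-(benzyloxy)-6-formyl-3-methoxy-1,9-dimethyl-11-oxo-4-[(triisopropylsilyloxy)methyl]-11H-dibenzo[b,e][1,4]dioxepine-7-carboxylate | COc1cc(C)c2c(c1CO[Si](C(C)C)(C(C)C)C(C)C)Oc1c(c(C)c(OCc3ccccc3)c(C(=O)OCc4ccccc4)c1C=O)OC2=O | intermediate
27 | racemic lactol: the target skeleton with CH2OTIPS on ring A, lactol carbon not defined | COc1cc(C)c2c(c1CO[Si](C(C)C)(C(C)C)C(C)C)Oc1c(c(C)c(O)c3c1C(O)OC3=O)OC2=O | intermediate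
28 | acetal of 27 with (S)-1-phenylethanol as the mixture of both epimers at the acetal carbon | COc1cc(C)c2c(c1CO[Si](C(C)C)(C(C)C)C(C)C)Oc1c(c(C)c(O)c3c1C(O[C@@H](C)c4ccccc4)OC3=O)OC2=O | intermediate
29 | (R)-acetal of 27 with (S)-1-phenylethanol | COc1cc(C)c2c(c1CO[Si](C(C)C)(C(C)C)C(C)C)Oc1c(c(C)c(O)c3c1[C@H](O[C@@H](C)c4ccccc4)OC3=O)OC2=O | intermediate
30 | 29 without the silyl group (free ring-A CH2OH, (R)-acetal, (S)-1-phenylethyl) | COc1cc(C)c2c(c1CO)Oc1c(c(C)c(O)c3c1[C@H](O[C@@H](C)c4ccccc4)OC3=O)OC2=O | intermediate
31 | target depsidone, (R)-lactol | COc1cc(C)c2c(c1CO)Oc1c(c(C)c(O)c3c1[C@H](O)OC3=O)OC2=O | target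

**Count**
Total: 18 steps. Longest linear sequence: 14 steps (steps 1–6, 9, 10, 13–18).

**Steps most likely to fail**

Step 13. Light may isomerise the enoate before or after the Wolff shift, after which the ketene is captured by its own ester oxygen; ketene dimerisation or acylation of the product phenol may also outrun the (2+2) addition. The fallback takes ring A from the aromatic pool and forms the depside by esterification. It sets out from phenol 8 and commercial methyl 2-hydroxy-4-methoxy-6-methylbenzoate. Rieche formylation (Cl2CHOMe, TiCl4) between the hydroxyl and methoxy groups should give methyl 3-formyl-2-hydroxy-4-methoxy-6-methylbenzoate F1. Reduction with NaBH4 gives methyl 2-hydroxy-3-(hydroxymethyl)-4-methoxy-6-methylbenzoate F2. Silylation of the primary alcohol (TIPSCl, imidazole) gives methyl 2-hydroxy-4-methoxy-6-methyl-3-[(triisopropylsilyloxy)methyl]benzoate F3, and LiOH in aqueous THF gives 2-hydroxy-4-methoxy-6-methyl-3-[(triisopropylsilyloxy)methyl]benzoic acid F4. Carbodiimide esterification of F4 with 8 returns to the route at 24.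

Step 14. The ring-A phenoxide may attack the ester-bearing ring-B carbon instead (Smiles-type migration), or lose silanolate toward an ortho-quinone methide, or insertion of copper into the doubly ortho-substituted C–Br bond may be slow and end in loss of bromine. The fallback activates the bromide for addition–elimination and sets out from 24. Dilute HCl in THF hydrolyses the acetal to the bromo aldehyde depside F5, in which the formyl group ortho to bromine activates that carbon. K2CO3 in DMF with gentle heating should then close the ring by intramolecular nucleophilic aromatic substitution. This gives 26, where the route is rejoined at the hydrogenolysis half of step 15.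

Step 16. Acetal formation with a secondary benzylic alcohol at the hindered lactol may be slow, the alcohol may ionise under the acid, and the two epimers may be hard to separate. The fallback separates enantiomers instead of diastereomers and sets out from 27. Benzyl alcohol and catalytic CSA give the racemic benzyl acetal F6. Preparative chromatography on a chiral stationary phase gives the (R)-benzyl acetal F7, and the other enantiomer is racemised under the acetalisation conditions and recycled. HF·pyridine gives the desilylated (R)-benzyl acetal F8, and hydrogenolysis over Pd/C in EtOAc returns to the route at 31.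

**Further compounds**
F1 | step 13 | methyl 3-formyl-2-hydroxy-4-methoxy-6-methylbenzoate | COC(=O)c1c(C)cc(OC)c(C=O)c1O
F2 | step 13 | methyl 2-hydroxy-3-(hydroxymethyl)-4-methoxy-6-methylbenzoate | COC(=O)c1c(C)cc(OC)c(CO)c1O
F3 | step 13 | methyl 2-hydroxy-4-methoxy-6-methyl-3-[(triisopropylsilyloxy)methyl]benzoate | COC(=O)c1c(C)cc(OC)c(CO[Si](C(C)C)(C(C)C)C(C)C)c1O
F4 | step 13 | 2-hydroxy-4-methoxy-6-methyl-3-[(triisopropylsilyloxy)methyl]benzoic acid | OC(=O)c1c(C)cc(OC)c(CO[Si](C(C)C)(C(C)C)C(C)C)c1O
F5 | step 14 | 3-(benzyloxy)-4-[(benzyloxy)carbonyl]-6-bromo-5-formyl-2-methylphenyl 2-hydroxy-4-methoxy-6-methyl-3-[(triisopropylsilyloxy)methyl]benzoate | COc1cc(C)c(C(=O)Oc2c(C)c(OCc3ccccc3)c(C(=O)OCc4ccccc4)c(C=O)c2Br)c(O)c1CO[Si](C(C)C)(C(C)C)C(C)C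
F6 | step 16 | racemic benzyl acetal of 27 | COc1cc(C)c2c(c1CO[Si](C(C)C)(C(C)C)C(C)C)Oc1c(c(C)c(O)c3c1C(OCc4ccccc4)OC3=O)OC2=O
F7 | step 16 | (R)-benzyl acetal of 27 | COc1cc(C)c2c(c1CO[Si](C(C)C)(C(C)C)C(C)C)Oc1c(c(C)c(O)c3c1[C@H](OCc4ccccc4)OC3=O)OC2=O
F8 | step 16 | (R)-benzyl acetal with free ring-A hydroxymethyl group | COc1cc(C)c2c(c1CO)Oc1c(c(C)c(O)c3c1[C@H](OCc4ccccc4)OC3=O)OC2=O
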